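**Plan**

1. Retrosynthesis: the acetate on O4 and the (R)-2-methylbutanoate on O3 come off first; C12 and C13 are traced to MeLi addition to a C7 ester (C11), C15 to a methyl coupling on C4, and O3/O4/H5 to carbonyl and alkene chemistry in ring A.
2. Ring B is then cut at C5–C6 and C6–C7. C4 and C8 carry oxygen in a 1,5 relationship across C5–C6–C7, and C7 bears C11 at the carboxyl level, so C6 is a bare CH2 between two enolisable carbons and is taken from formaldehyde.
3. The open keto β-keto ester is cut at C7–C8 (Roskamp homologation) and C9–C10 (conjugate addition to 3-methylcyclohexenone).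
4. Forward: ring A is bought, C10 is set, the chain is grown to the β-keto ester, and ring B closes in one flask by Knoevenagel condensation with CH2O and Michael attack through C5. Ring A is then taken through its 3,4-diosphenol to the 4-methyl-4-en-3-one, ring B to the isopropylidene ketone, and the two acylations come last.
5. Stereochemistry: C10 comes from the chiral NHC–Cu catalyst; C3 from Luche reduction (hydride on the α face); C4 and C5 together from hydroboration on the α face, opposite the C10 methyl; the acid stereocentre is bought. The C5 centre made in the ring closure is deliberately erased, because cis- and trans-fused 10-methyl-1-decalones are expected to be close in energy.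

Key step: step 6

Remark: eudesmane numbering is used throughout; β is the face of the C10 methyl and α the opposite face; "12,13,15-trinor" and "12,13-dinor" names denote the same skeleton without those methyl carbons.

**Route**

Step 1
Reactants: 1 3-methylcyclohex-2-en-1-one; 2 ethynyltrimethylsilane
Product: 3 (S)-3-methyl-3-[1-(trimethylsilyl)ethenyl]cyclohexan-1-one
Conditions: 2, (i-Bu)2AlH, hexanes–THF, 55 °C; then 1, Cu(OTf)2 (5 mol%), chiral sulfonate-bearing imidazolinium salt pre-treated with Ag2O (2.5 mol%), THF, −15 °C; aqueous potassium sodium tartrate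
Reagents that add atoms: ethynyltrimethylsilane, C#C[Si](C)(C)C
Why: Copper-catalysed asymmetric conjugate addition of the α-silyl vinylaluminium reagent (from hydroalumination of 2) to this β-substituted cyclic enone is a known reaction type on this substrate class, and the chiral NHC–Cu complex (ligand enantiomer chosen for the S ketone) selects the enone face and sets the quaternary C10.

Step 2
Reactants: 3 (S)-3-methyl-3-[1-(trimethylsilyl)ethenyl]cyclohexan-1-one
Product: 4 (S)-3-methyl-3-vinylcyclohexan-1-one
Conditions: CF3CO2H, CH2Cl2, 22 °C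
Reagents that add atoms: none
Why: Protodesilylation of the vinylsilane (ipso protonation assisted by the β-silicon effect, then loss of the silyl group) should leave the ketone and C10 untouched.

Step 3
Reactants: 4 (S)-3-methyl-3-vinylcyclohexan-1-one
Product: 5 (3R)-3-(2-hydroxyethyl)-3-methylcyclohexan-1-ol (both C1 epimers)
Conditions: BH3·THF (2 equiv), THF, 0 °C to rt; then NaOH, H2O2, 0 °C to rt
Reagents that add atoms: hydrogen peroxide, OO
Why: Anti-Markovnikov hydroboration–oxidation of the neopentyl-type vinyl group puts oxygen on the terminal carbon (C8), and the concurrent borane reduction of the ketone is harmless because both alcohols are oxidised in step 4.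

Step 4
Reactants: 5 (3R)-3-(2-hydroxyethyl)-3-methylcyclohexan-1-ol
Product: 6 2-[(1R)-1-methyl-3-oxocyclohexyl]acetaldehyde
Conditions: Dess–Martin periodinane (2.5 equiv), NaHCO3, CH2Cl2, 0 °C to rt
Reagents that add atoms: none
Why: Dess–Martin oxidation should take the primary alcohol to the aldehyde and the secondary alcohol back to the ketone under buffered, non-enolising conditions, and 6 is used at once to avoid aldol self-condensation.

Step 5
Reactants: 6 2-[(1R)-1-methyl-3-oxocyclohexyl]acetaldehyde; 7 methyl diazoacetate
Product: 8 methyl 4-[(1S)-1-methyl-3-oxocyclohexyl]-3-oxobutanoate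
Conditions: SnCl2 (10 mol%), 7 (1.2 equiv), CH2Cl2, rt
Reagents that add atoms: methyl diazoacetate, COC(=O)C=[N+]=[N-]
Why: Roskamp homologation (SnCl2-activated addition of the diazo ester to the aldehyde, 1,2-hydride shift and loss of N2) gives the β-keto ester, and ketones are inert under these conditions, so C4 needs no protection.

Step 6
Reactants: 8 methyl 4-[(1S)-1-methyl-3-oxocyclohexyl]-3-oxobutanoate; 9 formaldehyde
Product: 11 methyl (10R)-4,8-dioxo-12,13,15-trinoreudesman-11-oate (10-methyldecalin-4,8-dione with CO2Me on C7; C5 epimers; C7 enolisable), via methylene keto ester 10 (not isolated)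
Conditions: 37% aqueous CH2O (1.05 equiv, slow addition), pyrrolidine (30 mol%), AcOH (30 mol%), MeCN (0.02 M), 40 °C
Reagents that add atoms: formaldehyde, C=O
Why: Proposed new method: pyrrolidinium acetate should convert the β-keto ester carbon C7 and formaldehyde (through the Mannich base) into the 2-methylene β-keto ester 10, present only in low concentration, while the same amine turns the ring A ketone into its enamines, and the C4=C5 enamine then adds through C5 to C6 in an intramolecular Michael reaction before hydrolysis returns the ketone, so that C6–C7 and C5–C6 form in one flask. The closest known reaction type is the formaldehyde-mediated methylene bridging of two 1,3-dicarbonyl carbon acids (Knoevenagel condensation then Michael addition), joined here to the known amine-catalysed intramolecular Michael addition of ketones to alkylidene 1,3-dicarbonyl acceptors. Ring B closes in a 6-endo-trig mode (enolexo with respect to the enamine). The new centre C5 is not controlled and need not be, since it is flattened in step 9 and reset in step 13, and C7 stays enolisable. The step needs site selectivity only: condensation at C7 is secured by the acidity of the β-keto ester relative to the ketone, and attack through C5 by ring size, because the more accessible C3 enamine could only close a bridged eight-membered ring. High dilution and slow addition of formaldehyde are meant to suppress intermolecular Michael addition of a second β-keto ester.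

Step 7
Reactants: 11 methyl (10R)-4,8-dioxo-12,13,15-trinoreudesman-11-oate
Product: 12 methyl (10R)-8-(methoxymethoxy)-4-oxo-12,13,15-trinoreudesm-7-en-11-oate (C5 epimers)
Conditions: NaH (1.05 equiv), THF–DMPU, 0 °C; MOMCl (1.2 equiv), 0 °C
Reagents that add atoms: chloromethyl methyl ether, COCCl
Why: One equivalent of NaH deprotonates only the β-keto ester, and O-alkylation of this enolate with the hard electrophile MOMCl in a dipolar medium (enol ether formation) masks C8 as a vinylogous carbonate and leaves C4 as the only ketone.

Step 8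
Reactants: 12 methyl (10R)-8-(methoxymethoxy)-4-oxo-12,13,15-trinoreudesm-7-en-11-oate
Product: 13 methyl (10R)-3-hydroxy-8-(methoxymethoxy)-4-oxo-12,13,15-trinoreudesm-7-en-11-oate (C3 and C5 epimers)
Conditions: KN(SiMe3)2 (1.1 equiv), THF, −78 °C; 2-(phenylsulfonyl)-3-phenyloxaziridine, −78 °C; aqueous NH4Cl
Reagents that add atoms: 2-(phenylsulfonyl)-3-phenyloxaziridine, O=S(=O)(c1ccccc1)N1OC1c1ccccc1
Why: Kinetic deprotonation of the C4 ketone occurs at the methylene C3 and not at the hindered methine C5, and oxygen transfer from the N-sulfonyloxaziridine to the enolate (enolate α-hydroxylation) gives the acyloin, whose C3 and C5 configurations are irrelevant because both centres become trigonal in step 9.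

Step 9
Reactants: 13 methyl (10R)-3-hydroxy-8-(methoxymethoxy)-4-oxo-12,13,15-trinoreudesm-7-en-11-oate
Product: 15 methyl (10R)-4-hydroxy-8-(methoxymethoxy)-3-oxo-12,13,15-trinoreudesma-4,7-dien-11-oate (diosphenol), via 3,4-dione 14 (not isolated)
Conditions: Dess–Martin periodinane, NaHCO3, CH2Cl2, 0 °C to rt; then Et3N (0.2 equiv), CH2Cl2, rt
Reagents that add atoms: none
Why: Dess–Martin oxidation of the acyloin gives the 1,2-dione, which with base should settle as the more substituted conjugated diosphenol (4-hydroxy-4-en-3-one), so C5 becomes trigonal and both ring-fusion epimers converge.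

Step 10
Reactants: 15 methyl (10R)-4-hydroxy-8-(methoxymethoxy)-3-oxo-12,13,15-trinoreudesma-4,7-dien-11-oate
Product: 16 methyl (10R)-8-(methoxymethoxy)-3-oxo-4-[(trifluoromethylsulfonyl)oxy]-12,13,15-trinoreudesma-4,7-dien-11-oate
Conditions: PhNTf2 (1.2 equiv), Et3N, DMAP (10 mol%), CH2Cl2, 0 °C to rt
Reagents that add atoms: N-phenylbis(trifluoromethanesulfonimide), O=S(=O)(N(c1ccccc1)S(=O)(=O)C(F)(F)F)C(F)(F)F
Why: O-sulfonylation of the acidic diosphenol hydroxyl (enol triflate formation) turns the C4–O bond into a leaving group on the defined 4-ene, while the vinylogous carbonate in ring B has no free enol to react.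

Step 11
Reactants: 16 methyl (10R)-8-(methoxymethoxy)-3-oxo-4-[(trifluoromethylsulfonyl)oxy]-12,13,15-trinoreudesma-4,7-dien-11-oate
Product: 17 methyl (10R)-8-(methoxymethoxy)-3-oxo-12,13-dinoreudesma-4,7-dien-11-oate
Conditions: Me4Sn (3 equiv), Pd(PPh3)4 (5 mol%), LiCl (3 equiv), DMF, 70 °C
Reagents that add atoms: tetramethylstannane, C[Sn](C)(C)C
Why: Stille coupling of the α-triflyloxy enone with Me4Sn under neutral, LiCl-promoted conditions installs C15 on C4 and gives the 4-methyl-4-en-3-one without disturbing the doubly allylic C6 methylene.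

Step 12
Reactants: 17 methyl (10R)-8-(methoxymethoxy)-3-oxo-12,13-dinoreudesma-4,7-dien-11-oate
Product: 18 methyl (3S,10R)-3-hydroxy-8-(methoxymethoxy)-12,13-dinoreudesma-4,7-dien-11-oate (3β-OH)
Conditions: NaBH4, CeCl3·7H2O, MeOH, −78 to −40 °C
Reagents that add atoms: none
Why: In this Luche 1,2-reduction hydride should add to C3 axially from the α face, away from the C10 methyl, to give the pseudo-equatorial 3β-alcohol as in 10-methyl-4-en-3-ones of the steroid and eudesmane series, and the vinylogous carbonate is not reduced.

Step 13
Reactants: 18 methyl (3S,10R)-3-hydroxy-8-(methoxymethoxy)-12,13-dinoreudesma-4,7-dien-11-oate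
Product: 19 methyl (3S,4S,5R,10R)-3,4-dihydroxy-8-(methoxymethoxy)-12,13-dinoreudesm-7-en-11-oate (3β,4α-diol; 4β-CH3; 5α-H)
Conditions: BH3·THF (4 equiv), THF, 0 °C to rt; then NaOH, H2O2, 0 °C to rt
Reagents that add atoms: hydrogen peroxide, OO
Why: In this hydroboration–oxidation borane should add syn to the tetrasubstituted 4-ene from the α face, opposite the angular methyl and trans to the 3β-oxygen, with boron on C4 (next to the carbinol carbon, away from the neopentyl C5), so that oxidation with retention gives 4α-OH with 4β-CH3 and the trans ring fusion (5α-H) as known for 4-en-3β-ols of the steroid series, while the deactivated tetrasubstituted vinylogous carbonate of ring B should react more slowly.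

Step 14
Reactants: 19 methyl (3S,4S,5R,10R)-3,4-dihydroxy-8-(methoxymethoxy)-12,13-dinoreudesm-7-en-11-oate
Product: 21 (3S,4S,5R,10R)-3,4-dihydroxyeudesm-7(11)-en-8-one, via carbinol 20 (not isolated)
Conditions: MeLi (6 equiv), THF, −78 to 0 °C; then 1 M HCl, THF, 0 °C to rt
Reagents that add atoms: methyllithium, [Li]C
Why: Double 1,2-addition of MeLi to the ester (after deprotonation of the two hydroxyls) gives tertiary carbinol 20, and aqueous acid ionises this allylic alcohol with the help of the enol ether and hydrolyses the resulting oxocarbenium ion to the isopropylidene ketone (the standard conversion of a β-keto ester enol ether into an α-alkylidene ketone), with no stereocentre affected.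

Step 15
Reactants: 21 (3S,4S,5R,10R)-3,4-dihydroxyeudesm-7(11)-en-8-one; 22 (R)-2-methylbutanoic acid
Product: 23 (3S,4S,5R,10R)-4-hydroxy-8-oxoeudesm-7(11)-en-3-yl (2R)-2-methylbutanoate
Conditions: 22 (1.5 equiv), DCC, DMAP (20 mol%), CH2Cl2, 0 °C to rt
Reagents that add atoms: (R)-2-methylbutanoic acid, CC[C@@H](C)C(O)=O
Why: Steglich esterification should acylate the secondary equatorial 3β-hydroxyl selectively, the tertiary 4α-hydroxyl being inert under these conditions, and the simple α-branched acid should not epimerise through the acylpyridinium intermediate.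

Step 16
Reactants: 23 (3S,4S,5R,10R)-4-hydroxy-8-oxoeudesm-7(11)-en-3-yl (2R)-2-methylbutanoate
Product: 24 (3S,4S,5R,10R)-4-acetoxy-8-oxoeudesm-7(11)-en-3-yl (2R)-2-methylbutanoate (target)
Conditions: Ac2O (10 equiv), DMAP (2 equiv), Et3N, CH2Cl2, 40 °C
Reagents that add atoms: acetic anhydride, CC(=O)OC(C)=O
Why: DMAP-catalysed acetylation (acyl transfer through the N-acetylpyridinium ion) of the remaining equatorial tertiary alcohol with excess anhydride completes the target, and acyl migration is not expected because the secondary ester is already the less hindered one.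

**Compound list**

1 | 3-methylcyclohex-2-en-1-one | CC1=CC(=O)CCC1 | starting material
2 | ethynyltrimethylsilane | C#C[Si](C)(C)C | starting material
3 | (S)-3-methyl-3-[1-(trimethylsilyl)ethenyl]cyclohexan-1-one | O=C1CCC[C@](C)(C(=C)[Si](C)(C)C)C1 | intermediate
4 | (S)-3-methyl-3-vinylcyclohexan-1-one | O=C1CCC[C@](C)(C=C)C1 | intermediate
5 | (3R)-3-(2-hydroxyethyl)-3-methylcyclohexan-1-ol (both C1 epimers) | OC1CCC[C@](C)(CCO)C1 | intermediate
6 | 2-[(1R)-1-methyl-3-oxocyclohexyl]acetaldehyde | O=C1CCC[C@](C)(CC=O)C1 | intermediate
7 | methyl diazoacetate | COC(=O)C=[N+]=[N-] | starting material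
8 | methyl 4-[(1S)-1-methyl-3-oxocyclohexyl]-3-oxobutanoate | O=C1CCC[C@](C)(CC(=O)CC(=O)OC)C1 | intermediate
9 | formaldehyde (used as 37% aqueous solution) | C=O | starting material
10 | methyl 2-methylidene-4-[(1S)-1-methyl-3-oxocyclohexyl]-3-oxobutanoate (formed in the flask, not isolated) | O=C1CCC[C@](C)(CC(=O)C(=C)C(=O)OC)C1 | intermediate
11 | methyl (10R)-4,8-dioxo-12,13,15-trinoreudesman-11-oate (C5 epimers, C7 enolisable) | O=C1CCC[C@]2(C)CC(=O)C(C(=O)OC)CC12 | intermediate
12 | methyl (10R)-8-(methoxymethoxy)-4-oxo-12,13,15-trinoreudesm-7-en-11-oate (C5 epimers) | O=C1CCC[C@]2(C)CC(OCOC)=C(C(=O)OC)CC12 | intermediate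
13 | methyl (10R)-3-hydroxy-8-(methoxymethoxy)-4-oxo-12,13,15-trinoreudesm-7-en-11-oate (C3 and C5 epimers) | O=C1C(O)CC[C@]2(C)CC(OCOC)=C(C(=O)OC)CC12 | intermediate
14 | methyl (10R)-8-(methoxymethoxy)-3,4-dioxo-12,13,15-trinoreudesm-7-en-11-oate (C5 epimers, not isolated) | O=C1C(=O)CC[C@]2(C)CC(OCOC)=C(C(=O)OC)CC12 | intermediate
15 | methyl (10R)-4-hydroxy-8-(methoxymethoxy)-3-oxo-12,13,15-trinoreudesma-4,7-dien-11-oate | O=C1CC[C@]2(C)CC(OCOC)=C(C(=O)OC)CC2=C1O | intermediate
16 | methyl (10R)-8-(methoxymethoxy)-3-oxo-4-[(trifluoromethylsulfonyl)oxy]-12,13,15-trinoreudesma-4,7-dien-11-oate | O=C1CC[C@]2(C)CC(OCOC)=C(C(=O)OC)CC2=C1OS(=O)(=O)C(F)(F)F | intermediate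
17 | methyl (10R)-8-(methoxymethoxy)-3-oxo-12,13-dinoreudesma-4,7-dien-11-oate | O=C1CC[C@]2(C)CC(OCOC)=C(C(=O)OC)CC2=C1C | intermediate
18 | methyl (3S,10R)-3-hydroxy-8-(methoxymethoxy)-12,13-dinoreudesma-4,7-dien-11-oate | O[C@H]1CC[C@]2(C)CC(OCOC)=C(C(=O)OC)CC2=C1C | intermediate
19 | methyl (3S,4S,5R,10R)-3,4-dihydroxy-8-(methoxymethoxy)-12,13-dinoreudesm-7-en-11-oate | O[C@H]1CC[C@]2(C)CC(OCOC)=C(C(=O)OC)C[C@H]2[C@]1(C)O | intermediate
20 | (3S,4S,5R,10R)-8-(methoxymethoxy)eudesm-7-ene-3,4,11-triol (not isolated) | O[C@H]1CC[C@]2(C)CC(OCOC)=C(C(C)(C)O)C[C@H]2[C@]1(C)O | intermediate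
21 | (3S,4S,5R,10R)-3,4-dihydroxyeudesm-7(11)-en-8-one | O[C@H]1CC[C@]2(C)CC(=O)C(=C(C)C)C[C@H]2[C@]1(C)O | intermediate
22 | (R)-2-methylbutanoic acid | CC[C@@H](C)C(O)=O | starting material
23 | (3S,4S,5R,10R)-4-hydroxy-8-oxoeudesm-7(11)-en-3-yl (2R)-2-methylbutanoate | CC[C@@H](C)C(=O)O[C@H]1CC[C@]2(C)CC(=O)C(=C(C)C)C[C@H]2[C@]1(C)O | intermediate
24 | (3S,4S,5R,10R)-4-acetoxy-8-oxoeudesm-7(11)-en-3-yl (2R)-2-methylbutanoate | CC[C@@H](C)C(=O)O[C@H]1CC[C@]2(C)CC(=O)C(=C(C)C)C[C@H]2[C@]1(C)OC(C)=O | target

**Count and risks**

Total step count: 16. Longest linear sequence: 16 steps (from 1; compounds 2, 7, 9 and 22 are bought).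

Steps most likely to fail:

1. Step 6 (proposed new method). The methylene keto ester may be consumed by intermolecular Michael addition of a second β-keto ester, the ketone may undergo Mannich methylenation at C3, or the hindered C5 enamine may add too slowly. The fallback uses known reactions and makes the acceptor as a discrete compound. It sets out from 6: Morita–Baylis–Hillman reaction with methyl acrylate (DABCO) should give methyl 3-hydroxy-2-methylidene-4-[(1R)-1-methyl-3-oxocyclohexyl]butanoate F1. Dess–Martin oxidation of the allylic alcohol then gives 10, used at once. A base-mediated intramolecular Michael addition of the ring ketone (catalytic KOt-Bu, t-BuOH–THF, high dilution, equilibrating enolates so that only the six-membered closure through C5 is productive) returns to the route at 11.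

2. Step 13. Borane may also attack the ring B vinylogous carbonate (alkene hydroboration or slow ester reduction), or face selectivity on the tetrasubstituted alkene may be eroded. The fallback sets out from 17: Mukaiyama-type reductive α-hydroxylation of the enone (Mn(dpm)3 catalyst, PhSiH3, O2, i-PrOH–CH2Cl2, then P(OEt)3), with hydrogen-atom delivery to C5 and oxygen capture at C4 on the face opposite the C10 methyl, should give methyl (4S,5R,10R)-4-hydroxy-8-(methoxymethoxy)-3-oxo-12,13-dinoreudesm-7-en-11-oate F2. Reduction of the C3 ketone with NaBH4 (MeOH, −40 °C, axial hydride from the α face) returns to the route at 19.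

3. Step 9 (and with it step 10). The 3,4-dione may enolise toward C2 instead of C5; triflation and coupling of that tautomer would put the methyl on C3. The fallback avoids the diosphenol and sets out from 13: addition of MeMgBr–CeCl3 (THF, −78 °C) to the C4 ketone, which spares the vinylogous carbonate, should give methyl (10R)-3,4-dihydroxy-8-(methoxymethoxy)-12,13-dinoreudesm-7-en-11-oate F3. Dess–Martin oxidation of its secondary alcohol gives the α-ketol methyl (10R)-4-hydroxy-8-(methoxymethoxy)-3-oxo-12,13-dinoreudesm-7-en-11-oate F4. Dehydration with SOCl2–pyridine toward C5 (any exocyclic isomer equilibrated with DBU) returns to the route at 17.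

**Further compounds**

F1 | step 6 | methyl 3-hydroxy-2-methylidene-4-[(1R)-1-methyl-3-oxocyclohexyl]butanoate (carbinol epimers) | O=C1CCC[C@](C)(CC(O)C(=C)C(=O)OC)C1
F2 | step 13 | methyl (4S,5R,10R)-4-hydroxy-8-(methoxymethoxy)-3-oxo-12,13-dinoreudesm-7-en-11-oate | O=C1CC[C@]2(C)CC(OCOC)=C(C(=O)OC)C[C@H]2[C@]1(C)O
F3 | step 9 | methyl (10R)-3,4-dihydroxy-8-(methoxymethoxy)-12,13-dinoreudesm-7-en-11-oate (C3, C4 and C5 diastereomers) | OC1CC[C@]2(C)CC(OCOC)=C(C(=O)OC)CC2C1(C)O
F4 | step 9 | methyl (10R)-4-hydroxy-8-(methoxymethoxy)-3-oxo-12,13-dinoreudesm-7-en-11-oate (C4 and C5 diastereomers) | O=C1CC[C@]2(C)CC(OCOC)=C(C(=O)OC)CC2C1(C)O
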